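**Plan**

Numbering: C1 is the ring CH carrying the CH2O carbon C7, C2 the methyl-bearing sp2 carbon, C3 the olefinic CH, C4 the ring CH2, C5 the acyloxy CH, C6 the CMe2 carbon; the target is (1S,5R), cis, with an (R)-2-methylbutanoate.
Enabling feature: the C2=C3 double bond of the six-membered ring C1–C6 is the only ring bond whose formation leaves the stereocentres C1 and C5 and the quaternary C6 untouched, so the ring can be closed late on a chain that already carries them.
Retrosynthesis cuts the C7–O aryl ether (Mitsunobu), the C2=C3 alkene (ring-closing metathesis), the C5–O ester, the C4–C5 bond (allylboration) and the C1–C6 bond (Ireland–Claisen), back to an enone from a Wittig reaction.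
Forward, the acyclic chain C2–C1–C6–C5–C4–C3 is assembled first, the single carbocycle closes in step 8, and the coumarin is attached last.
Stereochemistry: C1 by 1,3-chirality transfer in the Ireland–Claisen step from a carbinol set by CBS reduction (its methyl ends on the olefin terminus and leaves as propene on ring closure); C5 by reagent-controlled Brown allylation; the acyl centre from (R)-2-methylbutanoic acid.

Key step: step 8

**Route**

Step 1
Reactants: 1 (4-methoxybenzyloxy)acetaldehyde; 2 3-(triphenylphosphoranylidene)butan-2-one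
Product: 3 (3E)-5-[(4-methoxybenzyl)oxy]-3-methylpent-3-en-2-one
Conditions: toluene, 80 °C
Reagents that add atoms: none
Why: Wittig olefination with a stabilised, α-branched keto ylide is under thermodynamic control at the oxaphosphetane stage and should give the E trisubstituted enone.

Step 2
Reactants: 3 (3E)-5-[(4-methoxybenzyl)oxy]-3-methylpent-3-en-2-one
Product: 4 (2R,3E)-5-[(4-methoxybenzyl)oxy]-3-methylpent-3-en-2-ol
Conditions: (S)-2-methyl-CBS-oxazaborolidine (10 mol %), catecholborane, toluene, −78 °C
Reagents that add atoms: none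
Why: Corey–Bakshi–Shibata reduction, in which the ketone binds the catalyst with the branched alkenyl group as the large and the methyl as the small substituent, so hydride reaches one face only and the new carbinol centre should be R, with 1,2- favoured over conjugate reduction.

Step 3
Reactants: 4 (2R,3E)-5-[(4-methoxybenzyl)oxy]-3-methylpent-3-en-2-ol; 5 isobutyryl chloride
Product: 6 (2R,3E)-5-[(4-methoxybenzyl)oxy]-3-methylpent-3-en-2-yl 2-methylpropanoate
Conditions: pyridine, DMAP (cat.), CH2Cl2, 0 °C to rt
Reagents that add atoms: none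
Why: DMAP-catalysed O-acylation of a secondary allylic alcohol, which does not touch the C–O stereocentre.

Step 4
Reactants: 6 (2R,3E)-5-[(4-methoxybenzyl)oxy]-3-methylpent-3-en-2-yl 2-methylpropanoate
Product: 9 (3S,4E)-3-{[(4-methoxybenzyl)oxy]methyl}-2,2,4-trimethylhex-4-en-1-ol, via silyl ketene acetal 7 (not isolated), via trimethylsilyl ester 8 (not isolated)
Conditions: LiN(iPr)2, THF, −78 °C; Me3SiCl, −78 to 65 °C; then LiAlH4, 0 °C
Reagents that add atoms: chlorotrimethylsilane, C[Si](C)(C)Cl (its silicon stays only in 7 and 8)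
Why: Ireland–Claisen rearrangement, in which the tetrasubstituted ketene acetal 7 (no E/Z issue) reacts through a chair transition state with the carbinol methyl equatorial, so the C–O bond of the R carbinol is exchanged suprafacially for the new C1–C6 bond, setting 3S and the E olefin by 1,3-chirality transfer, after which LiAlH4 reduces silyl ester 8 to the neopentyl alcohol.

Step 5
Reactants: 9 (3S,4E)-3-{[(4-methoxybenzyl)oxy]methyl}-2,2,4-trimethylhex-4-en-1-ol
Product: 10 (3S,4E)-3-{[(4-methoxybenzyl)oxy]methyl}-2,2,4-trimethylhex-4-enal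
Conditions: Dess–Martin periodinane, CH2Cl2, rt
Reagents that add atoms: none
Why: Dess–Martin oxidation of a primary neopentyl alcohol stops at the aldehyde, which has no α-hydrogen and therefore cannot enolise or epimerise.

Step 6
Reactants: 10 (3S,4E)-3-{[(4-methoxybenzyl)oxy]methyl}-2,2,4-trimethylhex-4-enal
Product: 12 (4R,6S,7E)-6-{[(4-methoxybenzyl)oxy]methyl}-5,5,7-trimethylnona-1,7-dien-4-ol, via diisopinocampheylborinate 11 (not isolated)
Conditions: (+)-Ipc2BOMe, CH2=CHCH2MgBr, Et2O, 0 °C to rt; then 10, −78 °C; NaOH, H2O2, 0 °C to rt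
Reagents that add atoms: B-allyldiisopinocampheylborane of the (−)-α-pinene series, C=CCB([C@H]1C[C@H]2C[C@@H]([C@@H]1C)C2(C)C)[C@H]1C[C@H]2C[C@@H]([C@@H]1C)C2(C)C, made in the flask from allylmagnesium bromide, C=CC[Mg]Br, and (+)-B-methoxydiisopinocampheylborane, COB([C@H]1C[C@H]2C[C@@H]([C@@H]1C)C2(C)C)[C@H]1C[C@H]2C[C@@H]([C@@H]1C)C2(C)C
Why: Brown allylboration through a closed six-membered chair transition state, in which, because 10 has no α-stereocentre, the isopinocampheyl groups decide the aldehyde face and should give the 4R carbinol, the minor C4 epimer being a separable diastereomer.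

Step 7
Reactants: 12 (4R,6S,7E)-6-{[(4-methoxybenzyl)oxy]methyl}-5,5,7-trimethylnona-1,7-dien-4-ol; 13 (R)-2-methylbutanoic acid
Product: 14 (4R,6S,7E)-6-{[(4-methoxybenzyl)oxy]methyl}-5,5,7-trimethylnona-1,7-dien-4-yl (2R)-2-methylbutanoate
Conditions: DCC, DMAP, CH2Cl2, 0 °C to rt
Reagents that add atoms: none
Why: Steglich esterification via the N-acylpyridinium ion acylates the hindered carbinol with retention at C5, and a simple α-alkyl acid should not lose its stereocentre under these conditions.

Step 8
Reactants: 14 (4R,6S,7E)-6-{[(4-methoxybenzyl)oxy]methyl}-5,5,7-trimethylnona-1,7-dien-4-yl (2R)-2-methylbutanoate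
Product: 15 (1R,5S)-5-{[(4-methoxybenzyl)oxy]methyl}-4,6,6-trimethylcyclohex-3-en-1-yl (2R)-2-methylbutanoate
Conditions: second-generation Grubbs catalyst (H2IMes)(PCy3)Cl2Ru=CHPh (5 mol %), toluene (0.005 M), 80 °C
Reagents that add atoms: none
Why: The ruthenium benzylidene initiates at the monosubstituted C3 olefin, the resulting alkylidene adds across the trisubstituted C2 olefin to a ruthenacyclobutane, and cycloreversion releases the C2=C3 ring alkene and a ruthenium ethylidene that carries the chain and is lost as propene. The closest known reaction type is ring-closing metathesis of a terminal olefin onto a more highly substituted olefin to give a trisubstituted cyclohexene. The one ring is closed by joining the two former olefin carbons C2 and C3 of the chain C3–C4–C5–C6–C1–C2, so the new double bond is endocyclic in a six-membered carbocycle and can only be Z. No stereocentre is created; C1 and C5 lie outside the reacting carbons and pass through unchanged. The step needs cyclisation to win over intermolecular metathesis at the terminal olefin, which the C6 gem-dimethyl group (chain folding), high dilution and the inability of the trisubstituted olefin to homodimerise should secure. The ester, the 4-methoxybenzyl ether and the acyl stereocentre are inert to the catalyst.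

Step 9
Reactants: 15 (1R,5S)-5-{[(4-methoxybenzyl)oxy]methyl}-4,6,6-trimethylcyclohex-3-en-1-yl (2R)-2-methylbutanoate
Product: 16 (1R,5S)-5-(hydroxymethyl)-4,6,6-trimethylcyclohex-3-en-1-yl (2R)-2-methylbutanoate
Conditions: DDQ, CH2Cl2/aqueous pH 7 buffer, 0 °C
Reagents that add atoms: none
Why: Oxidative 4-methoxybenzyl ether cleavage (hydride abstraction to the benzylic oxocarbenium ion, then hydrolysis) is selective for the electron-rich benzyl ether and leaves the ester and the trisubstituted alkene alone.

Step 10
Reactants: 16 (1R,5S)-5-(hydroxymethyl)-4,6,6-trimethylcyclohex-3-en-1-yl (2R)-2-methylbutanoate; 17 umbelliferone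
Product: 18 (1R,5S)-4,6,6-trimethyl-5-{[(2-oxo-2H-chromen-7-yl)oxy]methyl}cyclohex-3-en-1-yl (2R)-2-methylbutanoate
Conditions: PPh3, DIAD, THF, 0 °C to rt
Reagents that add atoms: none
Why: Mitsunobu etherification, in which the acidic phenol protonates the betaine and its phenoxide displaces the alkoxyphosphonium group at the primary, non-stereogenic C7 under neutral conditions that spare the ester and the coumarin lactone.

**Compound list**

1 | (4-methoxybenzyloxy)acetaldehyde | COc1ccc(COCC=O)cc1 | starting material
2 | 3-(triphenylphosphoranylidene)butan-2-one | CC(=O)C(C)=P(c1ccccc1)(c1ccccc1)c1ccccc1 | starting material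
3 | (3E)-5-[(4-methoxybenzyl)oxy]-3-methylpent-3-en-2-one | CC(=O)/C(C)=C/COCc1ccc(OC)cc1 | intermediate
4 | (2R,3E)-5-[(4-methoxybenzyl)oxy]-3-methylpent-3-en-2-ol | C[C@@H](O)/C(C)=C/COCc1ccc(OC)cc1 | intermediate
5 | isobutyryl chloride | CC(C)C(Cl)=O | starting material
6 | (2R,3E)-5-[(4-methoxybenzyl)oxy]-3-methylpent-3-en-2-yl 2-methylpropanoate | CC(C)C(=O)O[C@H](C)/C(C)=C/COCc1ccc(OC)cc1 | intermediate
7 | trimethylsilyl ketene acetal of 6, 1-{[(2R,3E)-5-[(4-methoxybenzyl)oxy]-3-methylpent-3-en-2-yl]oxy}-2-methyl-1-(trimethylsilyloxy)prop-1-ene | CC(C)=C(O[Si](C)(C)C)O[C@H](C)/C(C)=C/COCc1ccc(OC)cc1 | intermediate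
8 | trimethylsilyl (3S,4E)-3-{[(4-methoxybenzyl)oxy]methyl}-2,2,4-trimethylhex-4-enoate | C[Si](C)(C)OC(=O)C(C)(C)[C@@H](COCc1ccc(OC)cc1)/C(C)=C/C | intermediate
9 | (3S,4E)-3-{[(4-methoxybenzyl)oxy]methyl}-2,2,4-trimethylhex-4-en-1-ol | OCC(C)(C)[C@@H](COCc1ccc(OC)cc1)/C(C)=C/C | intermediate
10 | (3S,4E)-3-{[(4-methoxybenzyl)oxy]methyl}-2,2,4-trimethylhex-4-enal | O=CC(C)(C)[C@@H](COCc1ccc(OC)cc1)/C(C)=C/C | intermediate
11 | (4R,6S,7E)-6-{[(4-methoxybenzyl)oxy]methyl}-5,5,7-trimethylnona-1,7-dien-4-yl diisopinocampheylborinate | C=CC[C@@H](OB([C@H]1C[C@H]2C[C@@H]([C@@H]1C)C2(C)C)[C@H]1C[C@H]2C[C@@H]([C@@H]1C)C2(C)C)C(C)(C)[C@@H](COCc1ccc(OC)cc1)/C(C)=C/C | intermediate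
12 | (4R,6S,7E)-6-{[(4-methoxybenzyl)oxy]methyl}-5,5,7-trimethylnona-1,7-dien-4-ol | C=CC[C@@H](O)C(C)(C)[C@@H](COCc1ccc(OC)cc1)/C(C)=C/C | intermediate
13 | (R)-2-methylbutanoic acid | CC[C@@H](C)C(=O)O | starting material
14 | (4R,6S,7E)-6-{[(4-methoxybenzyl)oxy]methyl}-5,5,7-trimethylnona-1,7-dien-4-yl (2R)-2-methylbutanoate | CC[C@@H](C)C(=O)O[C@H](CC=C)C(C)(C)[C@@H](COCc1ccc(OC)cc1)/C(C)=C/C | intermediate
15 | (1R,5S)-5-{[(4-methoxybenzyl)oxy]methyl}-4,6,6-trimethylcyclohex-3-en-1-yl (2R)-2-methylbutanoate | CC[C@@H](C)C(=O)O[C@@H]1CC=C(C)[C@H](COCc2ccc(OC)cc2)C1(C)C | intermediate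
16 | (1R,5S)-5-(hydroxymethyl)-4,6,6-trimethylcyclohex-3-en-1-yl (2R)-2-methylbutanoate | CC[C@@H](C)C(=O)O[C@@H]1CC=C(C)[C@H](CO)C1(C)C | intermediate
17 | umbelliferone (7-hydroxycoumarin) | O=c1ccc2ccc(O)cc2o1 | starting material
18 | (1R,5S)-4,6,6-trimethyl-5-{[(2-oxo-2H-chromen-7-yl)oxy]methyl}cyclohex-3-en-1-yl (2R)-2-methylbutanoate | CC[C@@H](C)C(=O)O[C@@H]1CC=C(C)[C@H](COc2ccc3ccc(=O)oc3c2)C1(C)C | target

**Step count**

Total steps: 10. Longest linear sequence: 10 steps (1 to 18).

**Steps most likely to fail, with fallbacks**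

Step 8. Ring closure onto the hindered trisubstituted olefin may be slower than catalyst decay, so that intermolecular metathesis at the terminal olefin takes over. The fallback sets out from 14 and comes back at 15, making the same C2=C3 bond by carbonyl coupling. Ozonolysis of both olefins (O3, CH2Cl2, −78 °C; Me2S) would give the keto aldehyde (3R,5S)-5-{[(4-methoxybenzyl)oxy]methyl}-4,4-dimethyl-1,6-dioxoheptan-3-yl (2R)-2-methylbutanoate F1. Intramolecular McMurry coupling of its C3 aldehyde with the C2 methyl ketone (TiCl3(DME)1.5, Zn–Cu couple, DME, slow addition at high dilution) should then give 15.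

Step 10. Substitution at the β-branched C7 carbinol next to the quaternary centre may be sluggish, letting elimination of the alkoxyphosphonium group or acyl shift to the primary hydroxyl compete. The fallback sets out from 16 and comes back at 18 by forming the aryl–oxygen bond instead of the alkyl–oxygen bond. This is a palladium-catalysed C–O coupling of 16 with commercial 7-bromocoumarin (Pd2(dba)3, tBuBrettPhos, Cs2CO3, toluene, 80 °C), so steric hindrance at C7 no longer limits the bond-forming event. New compound on the way: none F0.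

Step 6. Reagent control over the two faces of the α-quaternary aldehyde may be incomplete, eroding the selectivity at C5. The fallback sets out from 10 and comes back at 12 by setting this centre through ketone reduction. Unselective addition of CH2=CHCH2MgBr (THF, −78 °C) would give the C4-epimeric mixture (6S,7E)-6-{[(4-methoxybenzyl)oxy]methyl}-5,5,7-trimethylnona-1,7-dien-4-ol F2. Dess–Martin oxidation would give the β,γ-unsaturated ketone (6S,7E)-6-{[(4-methoxybenzyl)oxy]methyl}-5,5,7-trimethylnona-1,7-dien-4-one F3. CBS reduction with (S)-2-methyl-CBS-oxazaborolidine and catecholborane (toluene, −78 °C), with the tertiary alkyl group as the large and the allyl group as the small substituent, should then deliver the 4R alcohol 12.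

**Further compounds**

F1 | step 8 | (3R,5S)-5-{[(4-methoxybenzyl)oxy]methyl}-4,4-dimethyl-1,6-dioxoheptan-3-yl (2R)-2-methylbutanoate | CC[C@@H](C)C(=O)O[C@H](CC=O)C(C)(C)[C@@H](COCc1ccc(OC)cc1)C(C)=O
F0 | step 10 | none | none
F2 | step 6 | (6S,7E)-6-{[(4-methoxybenzyl)oxy]methyl}-5,5,7-trimethylnona-1,7-dien-4-ol, mixture of C4 epimers | C=CCC(O)C(C)(C)[C@@H](COCc1ccc(OC)cc1)/C(C)=C/C
F3 | step 6 | (6S,7E)-6-{[(4-methoxybenzyl)oxy]methyl}-5,5,7-trimethylnona-1,7-dien-4-one | C=CCC(=O)C(C)(C)[C@@H](COCc1ccc(OC)cc1)/C(C)=C/C
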